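The winter flask is the one we are asked about: substrate at 2.0 M, closed and isothermal, followed through its first minutes. Beside it stands an autumn flask with a lower charge, followed for longer.

| flask | substrate | remark | time |
|---|---|---|---|
| winter | 2 M | the very flask that is asked about, followed so far |  |
| autumn | 1.3 M | run made earlier |  |
| flask | 2.0 M |  | 80 min |

| run | time / min | target / % | isomer of the product / % |
|---|---|---|---|
| winter | 0.500 | 12 | 4 |
| winter | 1.33 | 28 | 11 |
| winter | 3.00 | 48 | 18 |
| winter | 6.00 | 64 | 26 |
| autumn | 8.00 | 67 | 22 |
| autumn | 20.0 | 78 | 18 |
| autumn | 40.0 | 82 | 9 |
| autumn | 60.0 | 88 | 6 |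

(readings scatter by 2 percentage points)

- ratio of target to isomer of the product at 4.0 s
- ratio of target to isomer of the product at 80 min

- a reading or a percentage of target counts all its forms, free or not

Read across, the winter table gives target over isomer of the product as 3.00 in the first row and 2.46 in the last, with readings good to 2 percentage points. Summing the four rows gives 2.58. We read this as the selectivity factor of two parallel routes and carry it back to 4.0 s, earlier than any reading.

The autumn table shows something new: the isomer falls from 22% at 8.00 min to 6% at 60.0 min. Taken as first order, that fall gives 27.7 min. We call this τ, the drain half-life: the time in which the falling isomer of the product halves. Starting from the last winter reading, 26% at 6.00 min, τ leaves 4.09% at 80 min. If the rest of the charge is target, our ratio is 23.4.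

The forecast gives 2.6 and 22, on the ground that “the isomer later drains into target”. Its late number lies a little below ours.

The simulation gives 2.30 and 20.3.

    substrate ⇌ target (K = 8.10, k = 0.00460 s⁻¹)
    substrate ⇌ isomer of the product (K = 2.30, k = 0.00200 s⁻¹)
    substrate ⇌ third isomer (K = 1.00, k = 1.20 × 10⁻⁴ s⁻¹)
    crystals ⇌ target, rate k4*(cs4 - [target]) while solid is left; crystals form when [target] > cs4 (solubility = 0.190 M, k = 0.0160 s⁻¹)

In the winter flask the isomer of the product goes from 23.3% at 8.00 min to 4.54% at 80.0 min, a drain half-life of 30.5 min, beside the 27.7 min of τ as read from the autumn readings. The neighbouring flask is charged with 1.2 M of substrate. Our reckoning contains no charge, so τ gives it 23.4 again, but that flask gives 14.5, lower than our number. Its isomer of the product stands at 6.18%, which is 0.0742 M, against 0.0908 M in the winter flask.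

The data stem from a simulated flask on assumed constants; scatter was added.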